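Multiply the last Z reading of each earlier run by its X charge, with G counted in Z: beta then holds 0.0364 M and alpha 0.0385 M, although alpha got 1.51 times the X.

common to all: L 0.0624 M
- beta: X 0.073 M; run made earlier
- alpha: X 0.11 M; run made earlier
- flask: X 0.052 M; time 3.0 h

| run | time / h | Z / % | G / % |
|---|---|---|---|
| beta | 0.250 | 2.1 | 0.6 |
| beta | 0.417 | 5.8 | 0 |
| beta | 0.833 | 15.5 | 0 |
| beta | 1.50 | 33.1 | 1.9 |
| beta | 3.00 | 49.9 | 19.9 |
| alpha | 0.667 | 6.8 | 0 |
| alpha | 1.33 | 20.6 | 0 |
| alpha | 2.00 | 30.8 | 9.6 |
| alpha | 2.50 | 33.7 | 14.5 |
| alpha | 3.00 | 35.0 | 16.0 |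

(readings scatter by 1 percentage point)

- for Z the G are counted in
- as a solid, counted per litre of solution: X, G, L
- on the list of suspects stand: X <-> D; D + E -> Z; G <-> Z; L <-> E; Z <-> Q
- at the start none of X is in solution
- at the start none of L is in solution
- D means what is dissolved; the solid is not counted in it

* Z and G together at 3.0 h, in percent of the X charged
* concentration of D in solution at 3.0 h, in percent of saturation

My bench rule comes from those two readings. I call their mean w = 0.0375 M, the end output, meaning the molarity of Z and G at 3.0 h with 0.0624 M of L, taken as the same for any X charge. The yield in percent is then w over the X charged. For the flask, my own figure is 72.0 %.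

The rule has a border, found from the ratio of L to X. Beta has 0.855 and alpha 0.567, while the flask has 1.20, more than either and more than one. So in the flask X is, by charge, the limiting reagent, whereas in beta and alpha L is; the flask lies outside the two runs, and I expect less than my figure.

The forecast gives y as 60 % (50 % to 70 %), below my figure, and sat as 50 % (15 % to 100 %), on the ground that “Solid X is probably gone by 3 h and D is below saturation”.

The flask gives y = 51.8 % and sat = 7.59 %, which is 0.0269 M of Z and G, less than w.

    X ⇌ D, rate k1*(cs1 - [D]) while solid is left; crystals form when [D] > cs1 (solubility = 38.0 mM, k = 0.0320 /min)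
    D + E → Z (k = 1.20 /M/min)
    G ⇌ Z, rate k3*(cs3 - [Z]) while solid is left; crystals form when [Z] > cs3 (solubility = 21.0 mM, k = 0.280 /min)
    L ⇌ E, rate k4*(cs4 - [E]) while solid is left; crystals form when [E] > cs4 (solubility = 0.0500 M, k = 0.0170 /min)
    Z ⇌ Q (K = 1.60, k = 0.0130 /min)

In the flask the step from D and E to Z turned over 94.5 % of the X charged, more than the 72.0 % of the rule. The flask ends lower because Z goes on to Q: with the step from Z to Q struck out it holds 94.5 % of Z and G. A neighbour lies inside the border: the same flask with 0.13 M of X and so 0.480 equiv of L gets 28.8 % from w and gives 29.1 % when run.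

The readings are simulated with constants of no real substance, noise included.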